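**Plan**

- Ring A is the benzene ring C4a–C8a and ring B is the lactone ring O1–C2–C3–C4–C4a–C8a. The retrosynthesis first removes the silyl groups from O5 and O7, then cuts C3–C4, then the ester bond O1–C2, and last the C4–C4a (benzyl) and C8–acyl bonds back to phloroglucinol.
- The enabling feature is that C4 is doubly benzylic and, in the ring-opened form, is the CH2 of a 2-benzylphenol with two enantiotopic hydrogens. C3 is separated from the phenol oxygen on C8a only by the ester link O1–C2, so a diazoacetate on that oxygen places a carbene carbon within six-ring reach of C4.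
- Forward: ring A is bought. The C8 acyl chain and the C4 benzyl group are attached, O5 and O7 are silylated, and O1 is esterified and turned into the diazoacetate. Ring B then closes by C–H insertion, and desilylation finishes the synthesis.
- The only stereocentre, C4 (S), is created in the ring-B closure by a chiral dirhodium carboxamidate that selects one benzylic hydrogen. No later step touches it.

Key step: step 6

Assumption: the sense of induction of Rh2(MEPY)4 on this substrate class cannot be predicted with confidence; the route is written for the catalyst antipode giving (4S), and the first cyclisation would show which one that is.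

**Route**

Step 1
Reactants: 1 phloroglucinol; 2 3-phenylpropanoyl chloride
Product: 3 1-(2,4,6-trihydroxyphenyl)-3-phenylpropan-1-one
Conditions: AlCl3 (4 equiv), PhNO2, 0 to 60 °C; aq. HCl work-up
Reagents that add atoms: none
Why: Friedel–Crafts acylation of the threefold-symmetric, highly activated triol can give only one C-acyl product, and the new ketone deactivates the ring against a second acylation.

Step 2
Reactants: 3 1-(2,4,6-trihydroxyphenyl)-3-phenylpropan-1-one; 4 benzyl bromide
Product: 5 1-(3-benzyl-2,4,6-trihydroxyphenyl)-3-phenylpropan-1-one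
Conditions: NaOMe (1.0 equiv), MeOH, 0 °C to rt, 4 (0.9 equiv) added slowly
Reagents that add atoms: none
Why: Phenoxide C-alkylation (C-benzylation) of an acylphloroglucinol in a protic solvent, where the hydrogen-bonded oxygens leave the ring carbon as the nucleophile, puts the benzyl group on one of the two equivalent ring CH positions; the step is held below full conversion to limit dibenzylation.

Step 3
Reactants: 5 1-(3-benzyl-2,4,6-trihydroxyphenyl)-3-phenylpropan-1-one
Product: 6 1-[3-benzyl-4,6-bis(tert-butyldimethylsilyloxy)-2-hydroxyphenyl]-3-phenylpropan-1-one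
Conditions: TBSCl (2.1 equiv), imidazole, DMF, 0 °C to rt
Reagents that add atoms: tert-butyldimethylsilyl chloride, CC(C)(C)[Si](C)(C)Cl
Why: Phenol silylation should take the hydroxyl para to the ketone first (most acidic, not chelated) and then the chelated hydroxyl next to the ring hydrogen, leaving free the hydroxyl wedged between acyl and benzyl groups, which stays hydrogen-bonded to the ketone.

Step 4
Reactants: 6 1-[3-benzyl-4,6-bis(tert-butyldimethylsilyloxy)-2-hydroxyphenyl]-3-phenylpropan-1-one; 7 bromoacetyl bromide
Product: 8 2-benzyl-3,5-bis(tert-butyldimethylsilyloxy)-6-(3-phenylpropanoyl)phenyl bromoacetate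
Conditions: pyridine (1.5 equiv), CH2Cl2, −10 to 0 °C
Reagents that add atoms: none
Why: O-acylation of a phenol with an acyl bromide is reactive enough to esterify even a chelated, doubly flanked hydroxyl, as in the routine esterification of ortho-hydroxyaryl ketones, while the silyl ethers and the ketone are inert to cold pyridine.

Step 5
Reactants: 8 2-benzyl-3,5-bis(tert-butyldimethylsilyloxy)-6-(3-phenylpropanoyl)phenyl bromoacetate
Product: 10 2-benzyl-3,5-bis(tert-butyldimethylsilyloxy)-6-(3-phenylpropanoyl)phenyl diazoacetate, via N-alkylated ditosylhydrazide 9 (not isolated)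
Conditions: N,N'-ditosylhydrazine (2 equiv), DBU (5 equiv), THF, 0 °C, short reaction time
Reagents that add atoms: N,N'-ditosylhydrazine, Cc1ccc(cc1)S(=O)(=O)NNS(=O)(=O)c1ccc(C)cc1
Why: Diazoacetate formation from a bromoacetate by SN2 alkylation of the sulfonylhydrazide anion followed by two base-induced sulfinate eliminations (Bamford–Stevens-type) is fast at 0 °C, which should spare the aryl ester and the aryl silyl ethers.

Step 6
Reactants: 10 2-benzyl-3,5-bis(tert-butyldimethylsilyloxy)-6-(3-phenylpropanoyl)phenyl diazoacetate
Product: 11 (4S)-5,7-bis(tert-butyldimethylsilyloxy)-4-phenyl-8-(3-phenylpropanoyl)chroman-2-one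
Conditions: Rh2(MEPY)4 (1–2 mol %, antipode chosen for the 4S lactone), CH2Cl2, reflux, 10 added by syringe pump over several hours
Reagents that add atoms: none
Why: Proposed new method: Rh2(MEPY)4, dirhodium tetrakis[methyl 2-oxopyrrolidine-5-carboxylate] with a divalent rhodium core, expels N2 from 10 to give an electrophilic acceptor carbene at the future C3, which inserts into one benzylic C–H bond of the benzyl group on C4a through a concerted three-centre transition state with hydride-like transfer, forming C3–C4. The closest known reaction types are the enantioselective intramolecular C–H insertion of alkyl diazoacetates to γ-lactones under chiral dirhodium carboxamidates and the six-membered C–H insertion of ortho-alkoxyaryl diazo ketones to chroman-4-ones; an aryl diazoacetate closing onto an ortho benzyl group has not been demonstrated. Ring B closes as a six-membered δ-lactone by 1,6-insertion, the planar O1–C8a–C4a unit of ring A holding the carbene carbon and the C–H bond within reach once the aryl ester rotates into its E conformer. C4 is set by catalyst control: the chiral carboxamidate pocket around the carbene selects one of the two enantiotopic benzylic hydrogens, which fixes the (4S) configuration. The step needs chemoselectivity for this C–H bond over carbonyl-ylide formation at the C8 ketone, addition to the arenes and carbene dimerisation; both positions ortho to O1 are substituted so no five-membered closure is open, the doubly benzylic C–H bond is the most hydridic one in reach, the carboxamidate carbene is only weakly electrophilic towards arenes, the silyl ethers offer no activated C–H bond, and slow addition keeps the diazo concentration low.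

Step 7
Reactants: 11 (4S)-5,7-bis(tert-butyldimethylsilyloxy)-4-phenyl-8-(3-phenylpropanoyl)chroman-2-one
Product: 12 (4S)-5,7-dihydroxy-4-phenyl-8-(3-phenylpropanoyl)chroman-2-one
Conditions: HF·pyridine, THF–pyridine, 0 °C to rt
Reagents that add atoms: none
Why: Fluoride desilylation of aryl silyl ethers under mildly acidic conditions generates no phenoxide or hydroxide, so the aryl lactone should stay closed (no relactonisation onto O5), and C4, whose hydrogen is not acidic, keeps its configuration.

**Compound list**

1 | phloroglucinol | Oc1cc(O)cc(O)c1 | starting material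
2 | 3-phenylpropanoyl chloride | O=C(Cl)CCc1ccccc1 | starting material
3 | 1-(2,4,6-trihydroxyphenyl)-3-phenylpropan-1-one | O=C(CCc1ccccc1)c1c(O)cc(O)cc1O | intermediate
4 | benzyl bromide | BrCc1ccccc1 | starting material
5 | 1-(3-benzyl-2,4,6-trihydroxyphenyl)-3-phenylpropan-1-one | O=C(CCc1ccccc1)c1c(O)cc(O)c(Cc2ccccc2)c1O | intermediate
6 | 1-[3-benzyl-4,6-bis(tert-butyldimethylsilyloxy)-2-hydroxyphenyl]-3-phenylpropan-1-one | O=C(CCc1ccccc1)c1c(O[Si](C)(C)C(C)(C)C)cc(O[Si](C)(C)C(C)(C)C)c(Cc2ccccc2)c1O | intermediate
7 | bromoacetyl bromide | O=C(Br)CBr | starting material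
8 | 2-benzyl-3,5-bis(tert-butyldimethylsilyloxy)-6-(3-phenylpropanoyl)phenyl bromoacetate | O=C(CBr)Oc1c(Cc2ccccc2)c(O[Si](C)(C)C(C)(C)C)cc(O[Si](C)(C)C(C)(C)C)c1C(=O)CCc1ccccc1 | intermediate
9 | 2-benzyl-3,5-bis(tert-butyldimethylsilyloxy)-6-(3-phenylpropanoyl)phenyl [1,2-bis(4-methylbenzenesulfonyl)hydrazinyl]acetate (N-alkylated ditosylhydrazide) | Cc1ccc(cc1)S(=O)(=O)NN(CC(=O)Oc1c(Cc2ccccc2)c(O[Si](C)(C)C(C)(C)C)cc(O[Si](C)(C)C(C)(C)C)c1C(=O)CCc1ccccc1)S(=O)(=O)c1ccc(C)cc1 | intermediate
10 | 2-benzyl-3,5-bis(tert-butyldimethylsilyloxy)-6-(3-phenylpropanoyl)phenyl diazoacetate | [N-]=[N+]=CC(=O)Oc1c(Cc2ccccc2)c(O[Si](C)(C)C(C)(C)C)cc(O[Si](C)(C)C(C)(C)C)c1C(=O)CCc1ccccc1 | intermediate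
11 | (4S)-5,7-bis(tert-butyldimethylsilyloxy)-4-phenyl-8-(3-phenylpropanoyl)chroman-2-one | O=C1C[C@@H](c2ccccc2)c2c(O[Si](C)(C)C(C)(C)C)cc(O[Si](C)(C)C(C)(C)C)c(C(=O)CCc3ccccc3)c2O1 | intermediate
12 | (4S)-5,7-dihydroxy-4-phenyl-8-(3-phenylpropanoyl)chroman-2-one (CNP0321593.1) | O=C1C[C@@H](c2ccccc2)c2c(O)cc(O)c(C(=O)CCc3ccccc3)c2O1 | target

**Step count and risks**

Total step count: 7. Longest linear sequence: 7 steps (1 to 12).

Steps most likely to fail:

1. Step 6. The carbene may be diverted by attack of the C8 ketone oxygen (carbonyl ylide, then proton shift), by addition to ring A or to a phenyl ring (Buchner-type), or by dimerisation if rotation of the aryl ester into the reactive conformer is slow. Discrimination between the two enantiotopic hydrogens may also be insufficient. The fallback uses known chemistry, sets out from 1 (with 2) and comes back at 11. Pechmann-type condensation of 1 with ethyl propiolate (ZnCl2, 100 °C) should give 5,7-dihydroxy-2H-chromen-2-one F1. Friedel–Crafts acylation of F1 with 2 and AlCl3 in PhNO2, which for 5,7-dihydroxycoumarins is known to favour C8, should give 5,7-dihydroxy-8-(3-phenylpropanoyl)-2H-chromen-2-one F2 after removal of the C6 isomer. Silylation of both hydroxyls (TBSCl, imidazole, DMF) should give 5,7-bis(tert-butyldimethylsilyloxy)-8-(3-phenylpropanoyl)-2H-chromen-2-one F3. Hayashi–Miyaura asymmetric 1,4-addition of phenylboronic acid to F3, catalysed by Rh(acac)(C2H4)2 (monovalent rhodium) with SEGPHOS in dioxane–water at 60 °C, then places the phenyl group on C4 and should give 11. The ligand antipode is chosen to deliver (4S), expected to be (S)-SEGPHOS by analogy with unsubstituted coumarins.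

2. Step 3. Site selection between the two chelated hydroxyls may be incomplete, or silylation may run on to the third hydroxyl, so that the free hydroxyl ends up on the wrong side of the ketone. The fallback sets out from 3 and comes back at 6, and it also bypasses the C-benzylation of step 2. Silylation of symmetric 3 (TBSCl, imidazole, DMF) can give only one chelated bis-silyl ether, 1-[2-hydroxy-4,6-bis(tert-butyldimethylsilyloxy)phenyl]-3-phenylpropan-1-one F4. Iodination with N-iodosuccinimide in CH2Cl2 at 0 °C should go ortho to the free hydroxyl, the other ring position being shielded by two silyloxy groups, to give 1-[2-hydroxy-3-iodo-4,6-bis(tert-butyldimethylsilyloxy)phenyl]-3-phenylpropan-1-one F5. Negishi coupling of F5 with excess benzylzinc bromide, Pd2(dba)3 and SPhos (zerovalent palladium) in THF then installs the benzyl group at a defined position and should give 6.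

3. Step 5. Under DBU the substrate may lose an aryl silyl ether, transfer the acyl group from O1 to the α-carbon of the ketone (Baker–Venkataraman-type), or close the ester α-carbon onto the C8 ketone in an aldol-type reaction before the diazo group is formed. The fallback sets out from 6 and comes back at 10, avoiding both the bromoacetate and DBU. Acylation of 6 with glyoxylic acid chloride p-toluenesulfonylhydrazone and N,N-dimethylaniline in CH2Cl2 at 0 °C should give, in the flask, 2-benzyl-3,5-bis(tert-butyldimethylsilyloxy)-6-(3-phenylpropanoyl)phenyl 2-[2-(4-methylbenzenesulfonyl)hydrazinylidene]acetate F6. Addition of Et3N then eliminates sulfinate from F6 (Bamford–Stevens-type) and should give 10 under weaker base than DBU.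

Further compounds
F1 | step 6 | 5,7-dihydroxy-2H-chromen-2-one | O=c1ccc2c(O)cc(O)cc2o1
F2 | step 6 | 5,7-dihydroxy-8-(3-phenylpropanoyl)-2H-chromen-2-one | O=c1ccc2c(O)cc(O)c(C(=O)CCc3ccccc3)c2o1
F3 | step 6 | 5,7-bis(tert-butyldimethylsilyloxy)-8-(3-phenylpropanoyl)-2H-chromen-2-one | O=c1ccc2c(O[Si](C)(C)C(C)(C)C)cc(O[Si](C)(C)C(C)(C)C)c(C(=O)CCc3ccccc3)c2o1
F4 | step 3 | 1-[2-hydroxy-4,6-bis(tert-butyldimethylsilyloxy)phenyl]-3-phenylpropan-1-one | O=C(CCc1ccccc1)c1c(O)cc(O[Si](C)(C)C(C)(C)C)cc1O[Si](C)(C)C(C)(C)C
F5 | step 3 | 1-[2-hydroxy-3-iodo-4,6-bis(tert-butyldimethylsilyloxy)phenyl]-3-phenylpropan-1-one | O=C(CCc1ccccc1)c1c(O)c(I)c(O[Si](C)(C)C(C)(C)C)cc1O[Si](C)(C)C(C)(C)C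
F6 | step 5 | 2-benzyl-3,5-bis(tert-butyldimethylsilyloxy)-6-(3-phenylpropanoyl)phenyl 2-[2-(4-methylbenzenesulfonyl)hydrazinylidene]acetate | Cc1ccc(cc1)S(=O)(=O)NN=CC(=O)Oc1c(Cc2ccccc2)c(O[Si](C)(C)C(C)(C)C)cc(O[Si](C)(C)C(C)(C)C)c1C(=O)CCc1ccccc1
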